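**Retrosynthetic overview**

- The formyl groups and free phenols of the target are end-game changes on the arene of a spirochroman dimethyl ether: dibromination, lithiation/DMF, then thiolate demethylation.
- The strategy rests on the spiro carbon (C2 of ring C, C2' of ring B). It is tertiary, bound to the aryl ether oxygen O1 and allylic to the C1'=C8a' alkene of ring B. It is therefore the carbonyl carbon of a bicyclic enone: C2–C3 comes from 1,2-addition of a 2,2-diarylethyl cerium reagent, and O1–C2 from SN1 closure of ring C on the derived allyl cation.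
- The enone comes from (R)-citronellal and methyl vinyl ketone: amine-catalysed Michael addition (sets C4a), aldol condensation (ring B), conjugate ene reaction (ring A, sets C8), hydrogenation, and Saegusa–Ito return of the C1=C8a alkene.
- The cerium reagent comes from an (S)-2,2-diarylethyl iodide, made from 5,7-dimethoxycoumarin and phenylboronic acid by asymmetric 1,4-addition, lactone opening and Barton iodo-decarboxylation.
- Ring order: ring B, then ring A; the arene is bought; ring C (dihydropyran) closes last, in the key step.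

Key step: step 10

Remark on numbering: the bicyclic ketones carry naphthalenone numbers (C2 carbonyl, C1, C8a, C8, C5, C4a); in the spiro compounds these atoms are primed.

Remark on protection: the phenol that closes ring C is carried as its methoxymethyl (MOM) ether up to the key step, because a free ortho-hydroxyl beside a 2-iodoethyl chain would close to a dihydrobenzofuran under any basic treatment.

Assumption: the sense of induction of the prolinol ether (step 1) and of SEGPHOS (step 7) is taken from the accepted models for these catalyst classes; if a test run shows the opposite sense, the antipodal catalyst is used.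

**Route**

Step 1
Reactants: 1 (R)-citronellal; 2 methyl vinyl ketone
Product: 3 (2R,3R)-3,7-dimethyl-2-(3-oxobutyl)oct-6-enal
Conditions: 2 (1.5 equiv), (R)-2-[methoxy(diphenyl)methyl]pyrrolidine (5 mol %), ethyl 3,4-dihydroxybenzoate (20 mol %), neat, 4 °C
Reagents that add atoms: none
Why: Enamine-catalysed Michael addition in which the E-enamine of 1 reacts on the face remote from the diphenyl(methoxy)methyl group, so the R catalyst should set C2 as R whatever the C3 methyl group prefers.

Step 2
Reactants: 3 (2R,3R)-3,7-dimethyl-2-(3-oxobutyl)oct-6-enal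
Product: 4 (4R)-4-[(2R)-6-methylhept-5-en-2-yl]cyclohex-2-en-1-one
Conditions: KOH (0.1 M aq), n-Bu4NOH (cat.), Et2O/THF/H2O, reflux
Reagents that add atoms: none
Why: Intramolecular aldol condensation (Robinson-type closure of ring B) of the methyl ketone enolate onto the aldehyde, which should outrun enolisation of the α-branched aldehyde, so the centre that becomes C4a is kept and no new stereocentre is formed.

Step 3
Reactants: 4 (4R)-4-[(2R)-6-methylhept-5-en-2-yl]cyclohex-2-en-1-one
Product: 5 (4aR,5R,8R,8aR)-5-methyl-8-(prop-1-en-2-yl)octahydronaphthalen-2(1H)-one (cis-fused)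
Conditions: EtAlCl2 (1.2 equiv), CH2Cl2, −78 → −20 °C; 1 M HCl
Reagents that add atoms: none
Why: Lewis-acid-promoted intramolecular conjugate ene reaction in which the trisubstituted alkene adds axially to the β-carbon of the bound enone through a chair with the secondary methyl and the forming isopropenyl group equatorial, which should give the cis ring fusion (C8a) and set C8 with the isopropenyl group trans to the C8a–C1 bond.

Step 4
Reactants: 5 (4aR,5R,8R,8aR)-5-methyl-8-(prop-1-en-2-yl)octahydronaphthalen-2(1H)-one
Product: 6 (4aR,5R,8S,8aS)-5-methyl-8-(propan-2-yl)octahydronaphthalen-2(1H)-one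
Conditions: H2 (1 atm), RhCl(PPh3)3 (5 mol %), benzene/EtOH, 23 °C
Reagents that add atoms: none
Why: Homogeneous hydrogenation that saturates the 1,1-disubstituted alkene without moving it into the ring and leaves the ketone, so C8 keeps its configuration (the descriptor changes only through priorities).

Step 5
Reactants: 6 (4aR,5R,8S,8aS)-5-methyl-8-(propan-2-yl)octahydronaphthalen-2(1H)-one
Product: 7 trimethyl{[(4aR,5R,8S,8aS)-5-methyl-8-(propan-2-yl)-3,4,4a,5,6,7,8,8a-octahydronaphthalen-2-yl]oxy}silane
Conditions: Me3SiCl, NaI, Et3N, MeCN, 23 → 40 °C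
Reagents that add atoms: chlorotrimethylsilane, C[Si](C)(C)Cl
Why: Thermodynamic silyl enol ether formation (reversible silylation by Me3SiI made in the flask), in which the C1=C2 isomer should prevail because it puts C8 pseudoaxial on the allylic ring-fusion carbon and removes its gauche contact with C2, in line with the general enolisation of cis-fused 2-decalones toward the ring fusion; no stereocentre is touched.

Step 6
Reactants: 7 trimethyl{[(4aR,5R,8S,8aS)-5-methyl-8-(propan-2-yl)-3,4,4a,5,6,7,8,8a-octahydronaphthalen-2-yl]oxy}silane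
Product: 8 (4aR,5R,8S)-5-methyl-8-(propan-2-yl)-4,4a,5,6,7,8-hexahydronaphthalen-2(3H)-one
Conditions: Pd(OAc)2 (10 mol %), O2 (1 atm), DMSO, 23 °C
Reagents that add atoms: none
Why: Saegusa–Ito oxidation in which the palladium enolate bound at C1 has its only β-hydrogen at C8a and cis to the metal, so syn β-hydride elimination can give only the C1=C8a enone, and the neutral conditions leave the γ-centres C4a and C8 alone.

Step 7
Reactants: 9 5,7-dimethoxycoumarin; 10 phenylboronic acid
Product: 11 (4S)-5,7-dimethoxy-4-phenylchroman-2-one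
Conditions: 10 (5 equiv), Rh(acac)(C2H4)2 (3 mol %), (S)-SEGPHOS (3.3 mol %), dioxane/H2O (10:1), 60 °C
Reagents that add atoms: none
Why: Hayashi–Miyaura reaction in which phenylrhodium inserts the coumarin C3=C4 bond on one enantioface under ligand control and the oxa-π-allyl rhodium is hydrolysed; the S ligand is chosen because ligand and product descriptors match for simple coumarins.

Step 8
Reactants: 11 (4S)-5,7-dimethoxy-4-phenylchroman-2-one
Product: 14 (3S)-3-[2,4-dimethoxy-6-(methoxymethoxy)phenyl]-3-phenylpropanoic acid, via disodium phenoxide carboxylate 12 (not isolated), via bis-MOM ester 13 (not isolated)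
Conditions: NaOH (2.2 equiv), THF/H2O, 23 °C; evaporate; MOMCl (2.5 equiv), DMF, 0 → 23 °C; then 1 M NaOH, 23 °C; 1 M HCl to pH 4, 0 °C
Reagents that add atoms: sodium hydroxide, [Na+].[OH-]; chloromethyl methyl ether, COCCl
Why: Lactone saponification, Williamson-type O-alkylation of both oxyanions and selective hydrolysis of the labile MOM ester, which masks the phenol against relactonisation and later cyclisation without touching the stereocentre.

Step 9
Reactants: 14 (3S)-3-[2,4-dimethoxy-6-(methoxymethoxy)phenyl]-3-phenylpropanoic acid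
Product: 16 2-[(1S)-2-iodo-1-phenylethyl]-1,5-dimethoxy-3-(methoxymethoxy)benzene, via Barton ester 15 (not isolated)
Conditions: 1-hydroxypyridine-2(1H)-thione, DCC, DMAP (cat.), CH2Cl2, 0 → 23 °C, dark; then CHI3 (2 equiv), hν (tungsten lamp), 23 °C
Reagents that add atoms: iodoform, IC(I)I
Why: Barton decarboxylation with iodine-atom transfer, in which the primary radical should be trapped by CHI3 faster than a 1,2-aryl shift can occur, and the neutral radical conditions spare the electron-rich arene and the MOM ether.

Step 10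
Reactants: 16 2-[(1S)-2-iodo-1-phenylethyl]-1,5-dimethoxy-3-(methoxymethoxy)benzene; 8 (4aR,5R,8S)-5-methyl-8-(propan-2-yl)-4,4a,5,6,7,8-hexahydronaphthalen-2(3H)-one
Product: 20 (2S,4S,4'aR,5'R,8'S)-5,7-dimethoxy-5'-methyl-4-phenyl-8'-(propan-2-yl)-3',4',4'a,5',6',7',8'-heptahydrospiro[chromane-2,2'-naphthalene], via alkyllithium 17 (not isolated), via organocerium reagent 18 (not isolated), via tertiary allylic alcohol 19 (not isolated)
Conditions: 16 (1.3 equiv), t-BuLi (2.6 equiv), Et2O/pentane, −78 °C; CeCl3 (anhydrous, 1.4 equiv), THF, −78 °C; 8, THF, −78 °C; aq NaHCO3, extraction; crude 19, CSA (0.3 equiv), MeOH/CH2Cl2 (1:5), 0 → 23 °C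
Reagents that add atoms: none
Why: Iodine–lithium exchange gives 17, which is transmetalated to the weakly basic organocerium 18; this adds to the carbonyl carbon C2 of 8 instead of deprotonating it, and 1,4-addition is excluded because C8a is fully substituted, so the C2'–CH2 bond forms (19 as both carbinol epimers, which does not matter). CSA in the presence of methanol then ionises the tertiary allylic alcohol to a cyclohexenyl cation spanning C2', C1' and C8a' and cleaves the MOM acetal, and the phenol oxygen captures the cation at C2' in an SN1 etherification; the closest known reactions are organocerium 1,2-additions to enolisable enones and the acid-mediated chroman closure of phenols onto tertiary allylic cations. Ring C closes in a 6-exo-trig mode at the cation terminus that carries the tether, since attack at C8a' would need an eight-membered ring and the arene carbons cannot reach the cation. The new spiro stereocentre should be set by axial C–O bond formation on the half-chair of ring B, anti to the axial hydrogen at C4a'; this puts oxygen pseudoaxial and the larger CH2 pseudoequatorial, which should also be the more stable arrangement and can be reached by re-ionisation. The step needs 1,2-addition without enolisation (secured by cerium and the substituted β-carbon) and facial selectivity at the spiro carbon relative to the fixed benzylic and ring-fusion centres (secured by the conformational bias of ring B and by reversibility); the benzylic centre is not touched.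

Step 11
Reactants: 20 spirochroman dimethyl ether
Product: 21 (2S,4S,4'aR,5'R,8'S)-6,8-dibromo-5,7-dimethoxy-5'-methyl-4-phenyl-8'-(propan-2-yl)-3',4',4'a,5',6',7',8'-heptahydrospiro[chromane-2,2'-naphthalene]
Conditions: NBS (2.05 equiv), CH2Cl2, −20 → 0 °C, dark
Reagents that add atoms: N-bromosuccinimide, O=C1CCC(=O)N1Br
Why: Electrophilic aromatic bromination in which the two free positions of the trialkoxyarene should react far faster than the hindered trisubstituted alkene, and no acid is formed that could ionise the spiro ether.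

Step 12
Reactants: 21 dibromide
Product: 23 (2S,4S,4'aR,5'R,8'S)-5,7-dimethoxy-5'-methyl-4-phenyl-8'-(propan-2-yl)-3',4',4'a,5',6',7',8'-heptahydrospiro[chromane-2,2'-naphthalene]-6,8-dicarbaldehyde, via dilithio arene 22 (not isolated)
Conditions: t-BuLi (4.4 equiv), THF, −78 °C; DMF (6 equiv), −78 → 0 °C; aq NH4Cl
Reagents that add atoms: N,N-dimethylformamide, CN(C)C=O
Why: Double bromine–lithium exchange followed by Bouveault formylation, in which each aryllithium is flanked by two oxygens and is held after DMF addition as a hemiaminal alkoxide until work-up; the basic conditions keep the tertiary allylic aryl ether intact, which a Lewis-acid formylation would put at risk.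

Step 13
Reactants: 23 dialdehyde dimethyl ether
Product: 24 guajadial D, (2S,4S,4'aR,5'R,8'S)-5,7-dihydroxy-5'-methyl-4-phenyl-8'-(propan-2-yl)-3',4',4'a,5',6',7',8'-heptahydrospiro[chromane-2,2'-naphthalene]-6,8-dicarbaldehyde
Conditions: NaSEt (8 equiv), DMF, 100 °C; then 1 M HCl, 0 °C
Reagents that add atoms: none
Why: Nucleophilic SN2 demethylation by thiolate, in which both methoxy groups are ortho or para to formyl groups and so behave as vinylogous methyl esters, while the tertiary spiro C–O bond cannot be attacked; a boron or titanium halide is avoided because it would ionise that bond.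

**Compound list**

1 | (R)-citronellal | CC(C)=CCC[C@@H](C)CC=O | starting material
2 | methyl vinyl ketone | CC(=O)C=C | starting material
3 | (2R,3R)-3,7-dimethyl-2-(3-oxobutyl)oct-6-enal | CC(C)=CCC[C@@H](C)[C@@H](CCC(C)=O)C=O | intermediate
4 | (4R)-4-[(2R)-6-methylhept-5-en-2-yl]cyclohex-2-en-1-one | CC(C)=CCC[C@@H](C)[C@H]1CCC(=O)C=C1 | intermediate
5 | (4aR,5R,8R,8aR)-5-methyl-8-(prop-1-en-2-yl)octahydronaphthalen-2(1H)-one | CC(=C)[C@@H]1CC[C@@H](C)[C@H]2CCC(=O)C[C@@H]12 | intermediate
6 | (4aR,5R,8S,8aS)-5-methyl-8-(propan-2-yl)octahydronaphthalen-2(1H)-one | CC(C)[C@@H]1CC[C@@H](C)[C@H]2CCC(=O)C[C@@H]12 | intermediate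
7 | trimethyl{[(4aR,5R,8S,8aS)-5-methyl-8-(propan-2-yl)-3,4,4a,5,6,7,8,8a-octahydronaphthalen-2-yl]oxy}silane | CC(C)[C@@H]1CC[C@@H](C)[C@H]2CCC(O[Si](C)(C)C)=C[C@@H]12 | intermediate
8 | (4aR,5R,8S)-5-methyl-8-(propan-2-yl)-4,4a,5,6,7,8-hexahydronaphthalen-2(3H)-one | CC(C)[C@@H]1CC[C@@H](C)[C@H]2CCC(=O)C=C12 | intermediate
9 | 5,7-dimethoxycoumarin | COc1cc(OC)c2ccc(=O)oc2c1 | starting material
10 | phenylboronic acid | OB(O)c1ccccc1 | starting material
11 | (4S)-5,7-dimethoxy-4-phenylchroman-2-one | O=C1C[C@@H](c2ccccc2)c2c(OC)cc(OC)cc2O1 | intermediate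
12 | disodium (3S)-3-(2,4-dimethoxy-6-oxidophenyl)-3-phenylpropanoate | [Na+].[Na+].[O-]C(=O)C[C@@H](c1ccccc1)c1c(OC)cc(OC)cc1[O-] | intermediate
13 | methoxymethyl (3S)-3-[2,4-dimethoxy-6-(methoxymethoxy)phenyl]-3-phenylpropanoate | COCOC(=O)C[C@@H](c1ccccc1)c1c(OC)cc(OC)cc1OCOC | intermediate
14 | (3S)-3-[2,4-dimethoxy-6-(methoxymethoxy)phenyl]-3-phenylpropanoic acid | OC(=O)C[C@@H](c1ccccc1)c1c(OC)cc(OC)cc1OCOC | intermediate
15 | 2-thioxopyridin-1(2H)-yl (3S)-3-[2,4-dimethoxy-6-(methoxymethoxy)phenyl]-3-phenylpropanoate | O=C(C[C@@H](c1ccccc1)c1c(OC)cc(OC)cc1OCOC)ON1C=CC=CC1=S | intermediate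
16 | 2-[(1S)-2-iodo-1-phenylethyl]-1,5-dimethoxy-3-(methoxymethoxy)benzene | IC[C@@H](c1ccccc1)c1c(OC)cc(OC)cc1OCOC | intermediate
17 | {(2S)-2-[2,4-dimethoxy-6-(methoxymethoxy)phenyl]-2-phenylethyl}lithium | [Li]C[C@@H](c1ccccc1)c1c(OC)cc(OC)cc1OCOC | intermediate
18 | dichloro{(2S)-2-[2,4-dimethoxy-6-(methoxymethoxy)phenyl]-2-phenylethyl}cerium | Cl[Ce](Cl)C[C@@H](c1ccccc1)c1c(OC)cc(OC)cc1OCOC | intermediate
19 | (4aR,5R,8S)-2-{(2S)-2-[2,4-dimethoxy-6-(methoxymethoxy)phenyl]-2-phenylethyl}-5-methyl-8-(propan-2-yl)-2,3,4,4a,5,6,7,8-octahydronaphthalen-2-ol, both C2 epimers | CC(C)[C@@H]1CC[C@@H](C)[C@H]2CCC(O)(C[C@@H](c3ccccc3)c3c(OC)cc(OC)cc3OCOC)C=C12 | intermediate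
20 | (2S,4S,4'aR,5'R,8'S)-5,7-dimethoxy-5'-methyl-4-phenyl-8'-(propan-2-yl)-3',4',4'a,5',6',7',8'-heptahydrospiro[chromane-2,2'-naphthalene] | CC(C)[C@@H]1CC[C@@H](C)[C@H]2CC[C@@]3(C=C12)C[C@@H](c1ccccc1)c1c(OC)cc(OC)cc1O3 | intermediate
21 | 6,8-dibromo derivative of 20 | CC(C)[C@@H]1CC[C@@H](C)[C@H]2CC[C@@]3(C=C12)C[C@@H](c1ccccc1)c1c(OC)c(Br)c(OC)c(Br)c1O3 | intermediate
22 | 6,8-dilithio derivative of 20 | CC(C)[C@@H]1CC[C@@H](C)[C@H]2CC[C@@]3(C=C12)C[C@@H](c1ccccc1)c1c(OC)c([Li])c(OC)c([Li])c1O3 | intermediate
23 | 6,8-dicarbaldehyde of 20 (guajadial D dimethyl ether) | CC(C)[C@@H]1CC[C@@H](C)[C@H]2CC[C@@]3(C=C12)C[C@@H](c1ccccc1)c1c(OC)c(C=O)c(OC)c(C=O)c1O3 | intermediate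
24 | guajadial D | CC(C)[C@@H]1CC[C@@H](C)[C@H]2CC[C@@]3(C=C12)C[C@@H](c1ccccc1)c1c(O)c(C=O)c(O)c(C=O)c1O3 | target

**Step count and risks**

Total steps: 13. Longest linear sequence: 10 (steps 1–6, then 10–13).

Steps most likely to fail:

1. Step 10. The capture of the allyl cation may show poor facial selectivity at the spiro carbon, because the chroman half-chair (phenyl against the peri methoxy group) can oppose the bias of ring B. The cation may also be lost by E1 elimination, with scrambling of C4a' or C8' on re-protonation. The fallback sets out from enone 8, which is methylenated under non-basic Takai–Lombardo conditions (Zn, CH2Br2, TiCl4, THF) to (4aR,5R,8S)-5-methyl-2-methylidene-8-(propan-2-yl)-2,3,4,4a,5,6,7,8-octahydronaphthalene F1. (2-Hydroxy-4,6-dimethoxyphenyl)(phenyl)methanol F2, made from commercial 2-hydroxy-4,6-dimethoxybenzaldehyde and PhMgBr, is heated with F1 in toluene. It should lose water to the ortho-quinone methide 6-benzylidene-3,5-dimethoxycyclohexa-2,4-dien-1-one F3, which adds to the exocyclic methylene in an inverse-electron-demand hetero-Diels–Alder reaction with oxygen going to the spiro carbon. After chromatographic separation of the diastereomers the route is rejoined at 20, with no cation and no organometallic reagent involved.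

2. Step 5. Enolisation may go toward C3 instead of C1, so that the Saegusa–Ito step would deliver the isomeric C3=C4 enone. The fallback sets out from cyclohexenone 4 and fixes the regiochemistry with sulfur before ring A is closed. Weitz–Scheffer epoxidation (H2O2, NaOH, MeOH, 0 °C) gives the epoxy ketone F4, and thiophenol with base opens it at the α-carbon and dehydrates it to the 2-(phenylsulfanyl)cyclohexenone F5. The same EtAlCl2-promoted conjugate ene reaction should then give the cis-fused α-(phenylsulfanyl) ketone F6 with sulfur on C1. NaIO4 oxidises it to the sulfoxide F7, and heating in toluene over CaCO3 brings about syn elimination toward C8a, the only β-hydrogen, to the isopropenyl enone F8. Hydrogenation of the isopropenyl group with H2 and RhCl(PPh3)3 rejoins the route at 8.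

3. Step 7. Insertion of the hindered, electron-rich coumarin (peri methoxy group) may be so slow that protodeboronation consumes the phenylboronic acid. The fallback sets out from 9 and 10 and separates arylation from stereo-induction. Oxidative Heck arylation (Pd(OAc)2, 1,10-phenanthroline, O2, DMF) gives 5,7-dimethoxy-4-phenylcoumarin F9. CuH-catalysed asymmetric conjugate reduction follows (Cu(OAc)2·H2O, the DTBM-SEGPHOS antipode that gives the S centre, (EtO)2MeSiH, t-BuOH, toluene) and rejoins the route at 11.

Further compounds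
F1 | step 10 | (4aR,5R,8S)-5-methyl-2-methylidene-8-(propan-2-yl)-2,3,4,4a,5,6,7,8-octahydronaphthalene | CC(C)[C@@H]1CC[C@@H](C)[C@H]2CCC(=C)C=C12
F2 | step 10 | (2-hydroxy-4,6-dimethoxyphenyl)(phenyl)methanol | OC(c1ccccc1)c1c(O)cc(OC)cc1OC
F3 | step 10 | 6-benzylidene-3,5-dimethoxycyclohexa-2,4-dien-1-one | O=C1C=C(OC)C=C(OC)C1=Cc1ccccc1
F4 | step 5 | 2,3-epoxy-4-[(2R)-6-methylhept-5-en-2-yl]cyclohexan-1-one, (4R) | CC(C)=CCC[C@@H](C)[C@H]1CCC(=O)C2OC12
F5 | step 5 | (4R)-4-[(2R)-6-methylhept-5-en-2-yl]-2-(phenylsulfanyl)cyclohex-2-en-1-one | CC(C)=CCC[C@@H](C)[C@H]1CCC(=O)C(Sc2ccccc2)=C1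
F6 | step 5 | (4aR,5R,8R,8aR)-5-methyl-1-(phenylsulfanyl)-8-(prop-1-en-2-yl)octahydronaphthalen-2(1H)-one | CC(=C)[C@@H]1CC[C@@H](C)[C@H]2CCC(=O)C(Sc3ccccc3)[C@@H]12
F7 | step 5 | (4aR,5R,8R,8aR)-5-methyl-1-(phenylsulfinyl)-8-(prop-1-en-2-yl)octahydronaphthalen-2(1H)-one | CC(=C)[C@@H]1CC[C@@H](C)[C@H]2CCC(=O)C(S(=O)c3ccccc3)[C@@H]12
F8 | step 5 | (4aR,5R,8S)-5-methyl-8-(prop-1-en-2-yl)-4,4a,5,6,7,8-hexahydronaphthalen-2(3H)-one | CC(=C)[C@@H]1CC[C@@H](C)[C@H]2CCC(=O)C=C12
F9 | step 7 | 5,7-dimethoxy-4-phenylcoumarin | O=C1C=C(c2ccccc2)c2c(OC)cc(OC)cc2O1
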